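**Plan**
Labdane numbering is used: ring A is C1–C5 and C10, ring B is C5–C10, C17 is the exocyclic CH2, C19 the ester carbon, C20 the CH3 on C10, and C11–C16 the side chain.
Retrosynthesis: the C8=C17 methylenation and the C1–C2 saturation are undone first. C3–C4 and C5–C10 are then cut together (retro-[4+2]), which opens rings A and B to an acyclic (2E,8Z)-undeca-2,8,10-trienoate. That triene is cut at C2=C3 (Wittig), at O–C2/C8–C9 (hetero-Diels–Alder) and at C4=C5 (cross-metathesis).
Forward: citronellol supplies C9–C16, C10 and C20. A temporary dihydropyran ring (O–C8–C9–C10=C1–C2) is built first and opened to the (Z)-diene, and rings A and B then arise in one intramolecular Diels–Alder step. The C8 hydroxyl is a helper that ends as the exocyclic methylene.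
Enabling feature: the cis ring fusion with H-5, CH3-20 and CO2Me on one face of ring A, and C11 syn to CH3-20 on ring B. This is the pattern that a (Z)-diene C3=C2–C1=C10, tied through C9–C6 to an (E)-2-methyl-enoate C4=C5, is bound to give.
Stereochemistry: C13 is bought. C8 and C9 come from one catalytic enantioselective cycloaddition. C4, C5 and C10 are relayed from C9 and the two alkene geometries in the key step, and C8 is erased afterwards.

Key step: step 8

Assumption: the chromium Schiff-base catalyst of step 5 is taken to show the facial preference known for its additions of 1-methoxybutadiene to aliphatic aldehydes; the ligand from (1S,2R)-1-aminoindan-2-ol is specified on that basis, and its antipode would be used if a test run showed the opposite sense.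

Step 1
Reactants: 1 (S)-citronellol, (3S)-3,7-dimethyloct-6-en-1-ol
Product: 2 ({[(3S)-3,7-dimethyloct-6-en-1-yl]oxy}methyl)benzene
Conditions: NaH, BnBr, Bu4NI (cat.), THF, 0 °C → rt
Reagents that add atoms: benzyl bromide, BrCc1ccccc1
Why: Williamson ether synthesis; the benzyl ether should survive the ylides, acid and heat of steps 2–9 and is removed in the hydrogenation of step 10 without a separate step, and C13 is not touched.

Step 2
Reactants: 2 ({[(3S)-3,7-dimethyloct-6-en-1-yl]oxy}methyl)benzene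
Product: 4 (2E,6S)-8-(benzyloxy)-2,6-dimethyloct-2-enal, via allylic alcohol 3 (not isolated)
Conditions: SeO2 (0.3 equiv), t-BuOOH (3 equiv), salicylic acid (0.1 equiv), CH2Cl2, rt; then MnO2, CH2Cl2, rt
Reagents that add atoms: selenium dioxide, O=[Se]=O; tert-butyl hydroperoxide, CC(C)(C)OO
Why: Selenium dioxide allylic oxidation (ene reaction, then [2,3]-sigmatropic shift) takes the (E)-methyl group of the trisubstituted alkene, and MnO2 then oxidises only the allylic alcohol to the (E)-enal without changing the alkene geometry.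

Step 3
Reactants: 4 (2E,6S)-8-(benzyloxy)-2,6-dimethyloct-2-enal
Product: 5 ({[(3S,5E,7E)-8-methoxy-3,6-dimethylocta-5,7-dien-1-yl]oxy}methyl)benzene
Conditions: Ph3PCH2OMe chloride, KN(SiMe3)2, THF, −78 → 0 °C
Reagents that add atoms: (methoxymethyl)triphenylphosphonium chloride, COC[P+](c1ccccc1)(c1ccccc1)c1ccccc1.[Cl-]
Why: Wittig olefination of the enal with the methoxymethylene ylide adds C2 as an enol ether and leaves the (5E) alkene alone; the new enol ether is expected as a mixture of geometries, of which only the (7E) isomer can reach the s-cis form and enter step 5, so the mixture would be used as such.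

Step 4
Reactants: 6 pent-4-enal; 7 methyl methacrylate
Product: 8 methyl (2E)-2-methyl-6-oxohex-2-enoate
Conditions: second-generation Hoveyda–Grubbs catalyst RuCl2(H2IMes)(=CH-C6H4-2-O-i-Pr) (2 mol%), methyl methacrylate (5 equiv), CH2Cl2, 40 °C
Reagents that add atoms: none
Why: Olefin cross-metathesis of a terminal alkene with a 1,1-disubstituted acrylate should give the trisubstituted enoate with E geometry under thermodynamic control, and the aldehyde is tolerated by the ruthenium carbene.

Step 5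
Reactants: 5 ({[(3S,5E,7E)-8-methoxy-3,6-dimethylocta-5,7-dien-1-yl]oxy}methyl)benzene; 8 methyl (2E)-2-methyl-6-oxohex-2-enoate
Product: 9 methyl (2E)-5-[(2R,3R,6R)-3-[(3S)-5-(benzyloxy)-3-methylpentyl]-6-methoxy-4-methyl-3,6-dihydro-2H-pyran-2-yl]-2-methylpent-2-enoate
Conditions: CrCl(L) (5 mol%; L = dianion of (1S,2R)-1-{[3-(adamantan-1-yl)-2-hydroxy-5-methylbenzylidene]amino}indan-2-ol, trivalent chromium), 4 Å molecular sieves, neat, rt
Reagents that add atoms: none
Why: Catalytic enantioselective hetero-Diels–Alder reaction of a 1-alkoxydiene with an aldehyde bound to the chiral Lewis acid forms C8–C9 and O–C2 at once; the catalyst fixes the aldehyde face (C8), the endo transition state with the (E,E)-diene places C7, C11 and OMe all cis (C9), and the new ring locks C10=C1 in the Z geometry that step 8 needs.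

Step 6
Reactants: 9 methyl (2E)-5-[(2R,3R,6R)-3-[(3S)-5-(benzyloxy)-3-methylpentyl]-6-methoxy-4-methyl-3,6-dihydro-2H-pyran-2-yl]-2-methylpent-2-enoate
Product: 10 methyl (2E)-5-[(2R,3R)-3-[(3S)-5-(benzyloxy)-3-methylpentyl]-6-hydroxy-4-methyl-3,6-dihydro-2H-pyran-2-yl]-2-methylpent-2-enoate (both anomers)
Conditions: pyridinium p-toluenesulfonate (cat.), acetone–H2O (10:1), rt
Reagents that add atoms: water, O
Why: Mild acid hydrolysis of the allylic mixed acetal through the cyclic oxocarbenium ion leaves C8 and C9 untouched, and the six-membered lactol keeps the Z alkene from isomerising.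

Step 7
Reactants: 10 methyl (2E)-5-[(2R,3R)-3-[(3S)-5-(benzyloxy)-3-methylpentyl]-6-hydroxy-4-methyl-3,6-dihydro-2H-pyran-2-yl]-2-methylpent-2-enoate
Product: 12 methyl (2E,6R,7R,8Z)-7-[(3S)-5-(benzyloxy)-3-methylpentyl]-6-hydroxy-2,8-dimethylundeca-2,8,10-trienoate, via open hydroxy-enal 11 (not isolated)
Conditions: Ph3PCH3Br (4 equiv), KN(SiMe3)2 (3 equiv), THF, −20 → 0 °C; AcOH quench at −20 °C
Reagents that add atoms: methyltriphenylphosphonium bromide, C[P+](c1ccccc1)(c1ccccc1)c1ccccc1.[Br-]
Why: Wittig methylenation of the lactol through its open (Z)-hydroxy-enal form adds C3 and carries the ring-imposed Z geometry into the diene; the excess phosphonium salt should reprotonate the C8 alkoxide so that it does not add to the enoate.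

Step 8
Reactants: 12 methyl (2E,6R,7R,8Z)-7-[(3S)-5-(benzyloxy)-3-methylpentyl]-6-hydroxy-2,8-dimethylundeca-2,8,10-trienoate
Product: 13 methyl (1S,4aS,5R,6R,8aS)-5-[(3S)-5-(benzyloxy)-3-methylpentyl]-6-hydroxy-1,4a-dimethyl-1,2,4a,5,6,7,8,8a-octahydronaphthalene-1-carboxylate
Conditions: toluene (0.01 M), BHT (cat.), 170 °C, sealed tube
Reagents that add atoms: none
Why: Thermal, concerted but asynchronous [4+2] cycloaddition (intramolecular Diels–Alder reaction of a 1,7,9-decatriene with a terminally activated dienophile; the closest known type is the cyclisation of (Z)-diene decatrienoates to cis-fused octalins), in which the enoate β-carbon C5 bonds to the fully substituted diene terminus C10 and the α-carbon C4 to the unsubstituted terminus C3, so each new bond joins a hindered carbon to an unhindered one. Ring B closes through the C5–C10 bond over the four-carbon tether C6–C9 (six-membered, chair-like, fused mode), and ring A closes as the cyclohexene of the cycloaddition itself (C3–C4 and C5–C10, with C1=C2 left behind). Because the tether sits on the inside (Z) position of C10, it can reach the dienophile only with C6 exo, which forces the cis ring fusion at C5 (H-5 syn to CH3-20) and puts the ester endo; the E geometry of the enoate then fixes C4 (CO2Me syn to H-5), so C4, C5 and C10 follow from the two alkene geometries with no endo/exo choice left. The one open selectivity is the diene face, and C9 secures it: allylic 1,3-strain against the vinyl group holds H-9 in the diene plane, C8 with the tether goes to the reacting face and C11 to the far face (equatorial on the forming ring B, as is the 8-OH), which gives C10 with CH3-20 syn to C11. The same in-plane H-9 is poorly aligned for the competing [1,5]-hydrogen shift of (Z)-dienes.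

Step 9
Reactants: 13 methyl (1S,4aS,5R,6R,8aS)-5-[(3S)-5-(benzyloxy)-3-methylpentyl]-6-hydroxy-1,4a-dimethyl-1,2,4a,5,6,7,8,8a-octahydronaphthalene-1-carboxylate
Product: 14 methyl (1S,4aS,5R,8aS)-5-[(3S)-5-(benzyloxy)-3-methylpentyl]-1,4a-dimethyl-6-oxo-1,2,4a,5,6,7,8,8a-octahydronaphthalene-1-carboxylate
Conditions: Dess–Martin periodinane, NaHCO3, CH2Cl2, rt
Reagents that add atoms: none
Why: Dess–Martin oxidation of the secondary alcohol erases the helper stereocenter C8; the buffered, non-basic medium should leave C9, now α to the ketone, unchanged.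

Step 10
Reactants: 14 methyl (1S,4aS,5R,8aS)-5-[(3S)-5-(benzyloxy)-3-methylpentyl]-1,4a-dimethyl-6-oxo-1,2,4a,5,6,7,8,8a-octahydronaphthalene-1-carboxylate
Product: 15 methyl (1S,4aS,5R,8aS)-5-[(3S)-5-hydroxy-3-methylpentyl]-1,4a-dimethyl-6-oxodecahydronaphthalene-1-carboxylate
Conditions: H2 (1 atm), 10% Pd/C, EtOH–EtOAc, rt
Reagents that add atoms: none
Why: Heterogeneous hydrogenation saturates the cis-disubstituted C1=C2 alkene (no new stereocenter) and cleaves the benzyl ether by hydrogenolysis in the same operation; the ketone and the ester are inert under these conditions.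

Step 11
Reactants: 15 methyl (1S,4aS,5R,8aS)-5-[(3S)-5-hydroxy-3-methylpentyl]-1,4a-dimethyl-6-oxodecahydronaphthalene-1-carboxylate
Product: 16 methyl (1S,4aS,5R,8aS)-5-[(3S)-5-acetoxy-3-methylpentyl]-1,4a-dimethyl-6-oxodecahydronaphthalene-1-carboxylate
Conditions: Ac2O, pyridine, DMAP (cat.), CH2Cl2, 0 °C → rt
Reagents that add atoms: acetic anhydride, CC(=O)OC(C)=O
Why: Acylation of the only hydroxyl group (primary) under nucleophilic catalysis; the conditions are too mild to enolise the hindered ketone.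

Step 12
Reactants: 16 methyl (1S,4aS,5R,8aS)-5-[(3S)-5-acetoxy-3-methylpentyl]-1,4a-dimethyl-6-oxodecahydronaphthalene-1-carboxylate
Product: 17 methyl (1S,4aR,5S,8aS)-5-[(3S)-5-acetoxy-3-methylpentyl]-1,4a-dimethyl-6-methylidenedecahydronaphthalene-1-carboxylate (target)
Conditions: Zn, CH2Br2, TiCl4, THF–CH2Cl2, 0 °C → rt
Reagents that add atoms: dibromomethane, BrCBr
Why: Takai–Lombardo methylenation with the geminal dimetallic reagent converts the hindered ketone into the exocyclic methylene; the reagent is non-basic, so C9 should not epimerise, and it does not attack the acetate or the methyl ester.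

**Compound list**
1 | (S)-citronellol, (3S)-3,7-dimethyloct-6-en-1-ol | CC(C)=CCC[C@H](C)CCO | starting material
2 | ({[(3S)-3,7-dimethyloct-6-en-1-yl]oxy}methyl)benzene | CC(C)=CCC[C@H](C)CCOCc1ccccc1 | intermediate
3 | (2E,6S)-8-(benzyloxy)-2,6-dimethyloct-2-en-1-ol | OC/C(C)=C/CC[C@H](C)CCOCc1ccccc1 | intermediate (not isolated)
4 | (2E,6S)-8-(benzyloxy)-2,6-dimethyloct-2-enal | O=C/C(C)=C/CC[C@H](C)CCOCc1ccccc1 | intermediate
5 | ({[(3S,5E,7E)-8-methoxy-3,6-dimethylocta-5,7-dien-1-yl]oxy}methyl)benzene | CO/C=C/C(C)=C/CC[C@H](C)CCOCc1ccccc1 | intermediate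
6 | pent-4-enal | C=CCCC=O | starting material
7 | methyl methacrylate | C=C(C)C(=O)OC | starting material
8 | methyl (2E)-2-methyl-6-oxohex-2-enoate | O=CCC/C=C(\C)C(=O)OC | intermediate
9 | methyl (2E)-5-[(2R,3R,6R)-3-[(3S)-5-(benzyloxy)-3-methylpentyl]-6-methoxy-4-methyl-3,6-dihydro-2H-pyran-2-yl]-2-methylpent-2-enoate | CO[C@H]1C=C(C)[C@@H](CC[C@H](C)CCOCc2ccccc2)[C@@H](CC/C=C(\C)C(=O)OC)O1 | intermediate
10 | methyl (2E)-5-[(2R,3R)-3-[(3S)-5-(benzyloxy)-3-methylpentyl]-6-hydroxy-4-methyl-3,6-dihydro-2H-pyran-2-yl]-2-methylpent-2-enoate | OC1C=C(C)[C@@H](CC[C@H](C)CCOCc2ccccc2)[C@@H](CC/C=C(\C)C(=O)OC)O1 | intermediate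
11 | methyl (2E,6R,7R,8Z)-7-[(3S)-5-(benzyloxy)-3-methylpentyl]-6-hydroxy-2,8-dimethyl-10-oxodeca-2,8-dienoate | O=C/C=C(/C)[C@@H](CC[C@H](C)CCOCc1ccccc1)[C@H](O)CC/C=C(\C)C(=O)OC | intermediate (not isolated)
12 | methyl (2E,6R,7R,8Z)-7-[(3S)-5-(benzyloxy)-3-methylpentyl]-6-hydroxy-2,8-dimethylundeca-2,8,10-trienoate | C=C/C=C(/C)[C@@H](CC[C@H](C)CCOCc1ccccc1)[C@H](O)CC/C=C(\C)C(=O)OC | intermediate
13 | methyl (1S,4aS,5R,6R,8aS)-5-[(3S)-5-(benzyloxy)-3-methylpentyl]-6-hydroxy-1,4a-dimethyl-1,2,4a,5,6,7,8,8a-octahydronaphthalene-1-carboxylate | O[C@@H]1CC[C@H]2[C@](C)(C=CC[C@]2(C)C(=O)OC)[C@H]1CC[C@H](C)CCOCc1ccccc1 | intermediate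
14 | methyl (1S,4aS,5R,8aS)-5-[(3S)-5-(benzyloxy)-3-methylpentyl]-1,4a-dimethyl-6-oxo-1,2,4a,5,6,7,8,8a-octahydronaphthalene-1-carboxylate | O=C1CC[C@H]2[C@](C)(C=CC[C@]2(C)C(=O)OC)[C@H]1CC[C@H](C)CCOCc1ccccc1 | intermediate
15 | methyl (1S,4aS,5R,8aS)-5-[(3S)-5-hydroxy-3-methylpentyl]-1,4a-dimethyl-6-oxodecahydronaphthalene-1-carboxylate | O=C1CC[C@H]2[C@](C)(CCC[C@]2(C)C(=O)OC)[C@H]1CC[C@H](C)CCO | intermediate
16 | methyl (1S,4aS,5R,8aS)-5-[(3S)-5-acetoxy-3-methylpentyl]-1,4a-dimethyl-6-oxodecahydronaphthalene-1-carboxylate | O=C1CC[C@H]2[C@](C)(CCC[C@]2(C)C(=O)OC)[C@H]1CC[C@H](C)CCOC(C)=O | intermediate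
17 | methyl (1S,4aR,5S,8aS)-5-[(3S)-5-acetoxy-3-methylpentyl]-1,4a-dimethyl-6-methylidenedecahydronaphthalene-1-carboxylate | C=C1CC[C@H]2[C@](C)(CCC[C@]2(C)C(=O)OC)[C@H]1CC[C@H](C)CCOC(C)=O | target

**Step count**
Total: 12 steps. Longest linear sequence: 11 steps (steps 1–3 and 5–12); step 4 is a one-step side branch.

**Steps most likely to fail**

Step 8. The cycloaddition may be too slow below the temperature at which the (Z)-diene isomerises by [1,5]-hydrogen shift or the free hydroxyl adds to the enoate, because both the diene terminus and the dienophile are hindered. The fallback sets out from 12 and comes back at 13; it raises the dienophile to the aldehyde oxidation level, which reacts much faster and accepts Lewis-acid catalysis at low temperature. Reduction of 12 with i-Bu2AlH (CH2Cl2, −78 °C) would give the triene diol F1. MnO2 would oxidise only its allylic primary alcohol to the hydroxy trienal F2. F2 would be cyclised with Me2AlCl (2.2 equiv, CH2Cl2, −78 → −20 °C, the first equivalent being taken up by the hydroxyl) to the bicyclic aldehyde F3 under the same geometric control. Pinnick oxidation (NaClO2, NaH2PO4, 2-methylbut-2-ene, t-BuOH–H2O) would give the bicyclic acid F4, and Me3SiCHN2 in toluene–MeOH would return 13.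

Step 5. The trisubstituted alkoxydiene may react too slowly with an unactivated aldehyde, or the facial selectivity may be poor. The fallback sets out from 3 and comes back at 14; it forms C8–C9 by allylboration and the Z alkene through a silicon tether, and it runs through the C8-epimeric series, which converges when C8 is oxidised. Alcohol 3, isolated after NaBH4 treatment of the crude selenium dioxide product, would be borylated (B2pin2, Pd(MeCN)4(BF4)2 cat., p-TsOH cat., DMSO–MeOH) to the (E)-allylboronate F5. Addition of F5 to 8, catalysed by the enantiomer of 3,3'-bis(2,4,6-triisopropylphenyl)-1,1'-binaphthyl-2,2'-diyl hydrogen phosphate that delivers the 7R configuration, would pass through a chair transition state to the anti homoallylic alcohol F6. Silylation with chloro(dimethyl)vinylsilane (Et3N, CH2Cl2) would give the vinylsilyl ether F7. Ring-closing metathesis with Mo(=CHCMe2Ph)(=N-2,6-i-Pr2C6H3)[OCMe(CF3)2]2 would give the cyclic siloxane F8, and Hiyama–Denmark coupling with vinyl bromide (Bu4NF, Pd(dba)2, THF) the C8-epimeric triene F9. Cycloaddition as in step 8 (now with an axial 8-OH, so expected slower but with the same sense) would give the C8-epimeric cycloadduct F10, and the oxidation of step 9 would give 14.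

Step 7. The C8 alkoxide may add to the enoate, or the open hydroxy-enal may isomerise from Z to E under the basic conditions. The fallback sets out from 5 and comes back at 12; it installs the enoate after the diene and holds the C8 oxygen in a lactone meanwhile. Diene 5 and commercial methyl 4-oxobutanoate would give, under the conditions of step 5, the ester adduct F11, and hydrolysis as in step 6 would give the ester lactol F12. Wittig methylenation as in step 7 would give the dienyl hydroxy ester F13, which is expected to close in the flask to the dienyl γ-lactone F14. i-Bu2AlH (CH2Cl2, −78 °C) would reduce it to the γ-lactol F15, and methyl 2-(triphenylphosphoranylidene)propanoate (toluene, 80 °C, no base) would open this to 12.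

**Further compounds**
F1 | step 8 | (2E,6R,7R,8Z)-7-[(3S)-5-(benzyloxy)-3-methylpentyl]-2,8-dimethylundeca-2,8,10-triene-1,6-diol | C=C/C=C(/C)[C@@H](CC[C@H](C)CCOCc1ccccc1)[C@H](O)CC/C=C(\C)CO
F2 | step 8 | (2E,6R,7R,8Z)-7-[(3S)-5-(benzyloxy)-3-methylpentyl]-6-hydroxy-2,8-dimethylundeca-2,8,10-trienal | C=C/C=C(/C)[C@@H](CC[C@H](C)CCOCc1ccccc1)[C@H](O)CC/C=C(\C)C=O
F3 | step 8 | (1S,4aS,5R,6R,8aS)-5-[(3S)-5-(benzyloxy)-3-methylpentyl]-6-hydroxy-1,4a-dimethyl-1,2,4a,5,6,7,8,8a-octahydronaphthalene-1-carbaldehyde | O[C@@H]1CC[C@H]2[C@](C)(C=CC[C@]2(C)C=O)[C@H]1CC[C@H](C)CCOCc1ccccc1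
F4 | step 8 | (1S,4aS,5R,6R,8aS)-5-[(3S)-5-(benzyloxy)-3-methylpentyl]-6-hydroxy-1,4a-dimethyl-1,2,4a,5,6,7,8,8a-octahydronaphthalene-1-carboxylic acid | O[C@@H]1CC[C@H]2[C@](C)(C=CC[C@]2(C)C(=O)O)[C@H]1CC[C@H](C)CCOCc1ccccc1
F5 | step 5 | 2-[(2E,6S)-8-(benzyloxy)-2,6-dimethyloct-2-en-1-yl]-4,4,5,5-tetramethyl-1,3,2-dioxaborolane | CC1(C)OB(C/C(C)=C/CC[C@H](C)CCOCc2ccccc2)OC1(C)C
F6 | step 5 | methyl (2E,6S,7R)-7-[(3S)-5-(benzyloxy)-3-methylpentyl]-6-hydroxy-2,8-dimethylnona-2,8-dienoate | C=C(C)[C@@H](CC[C@H](C)CCOCc1ccccc1)[C@@H](O)CC/C=C(\C)C(=O)OC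
F7 | step 5 | methyl (2E,6S,7R)-7-[(3S)-5-(benzyloxy)-3-methylpentyl]-6-{[ethenyl(dimethyl)silyl]oxy}-2,8-dimethylnona-2,8-dienoate | C=C[Si](C)(C)O[C@@H](CC/C=C(\C)C(=O)OC)[C@H](CC[C@H](C)CCOCc1ccccc1)C(C)=C
F8 | step 5 | methyl (2E)-5-[(5R,6S)-5-[(3S)-5-(benzyloxy)-3-methylpentyl]-2,2,4-trimethyl-5,6-dihydro-2H-1,2-oxasilin-6-yl]-2-methylpent-2-enoate | C[Si]1(C)C=C(C)[C@@H](CC[C@H](C)CCOCc2ccccc2)[C@H](CC/C=C(\C)C(=O)OC)O1
F9 | step 5 | methyl (2E,6S,7R,8Z)-7-[(3S)-5-(benzyloxy)-3-methylpentyl]-6-hydroxy-2,8-dimethylundeca-2,8,10-trienoate | C=C/C=C(/C)[C@@H](CC[C@H](C)CCOCc1ccccc1)[C@@H](O)CC/C=C(\C)C(=O)OC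
F10 | step 5 | methyl (1S,4aS,5R,6S,8aS)-5-[(3S)-5-(benzyloxy)-3-methylpentyl]-6-hydroxy-1,4a-dimethyl-1,2,4a,5,6,7,8,8a-octahydronaphthalene-1-carboxylate | O[C@H]1CC[C@H]2[C@](C)(C=CC[C@]2(C)C(=O)OC)[C@H]1CC[C@H](C)CCOCc1ccccc1
F11 | step 7 | methyl 3-[(2R,3R,6R)-3-[(3S)-5-(benzyloxy)-3-methylpentyl]-6-methoxy-4-methyl-3,6-dihydro-2H-pyran-2-yl]propanoate | CO[C@H]1C=C(C)[C@@H](CC[C@H](C)CCOCc2ccccc2)[C@@H](CCC(=O)OC)O1
F12 | step 7 | methyl 3-[(2R,3R)-3-[(3S)-5-(benzyloxy)-3-methylpentyl]-6-hydroxy-4-methyl-3,6-dihydro-2H-pyran-2-yl]propanoate | OC1C=C(C)[C@@H](CC[C@H](C)CCOCc2ccccc2)[C@@H](CCC(=O)OC)O1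
F13 | step 7 | methyl (4R,5R,6Z)-5-[(3S)-5-(benzyloxy)-3-methylpentyl]-4-hydroxy-6-methylnona-6,8-dienoate | C=C/C=C(/C)[C@@H](CC[C@H](C)CCOCc1ccccc1)[C@H](O)CCC(=O)OC
F14 | step 7 | (5R)-5-[(3S,6R,7Z)-1-(benzyloxy)-3,7-dimethyldeca-7,9-dien-6-yl]oxolan-2-one | C=C/C=C(/C)[C@@H](CC[C@H](C)CCOCc1ccccc1)[C@H]1CCC(=O)O1
F15 | step 7 | (5R)-5-[(3S,6R,7Z)-1-(benzyloxy)-3,7-dimethyldeca-7,9-dien-6-yl]oxolan-2-ol | C=C/C=C(/C)[C@@H](CC[C@H](C)CCOCc1ccccc1)[C@H]1CCC(O)O1
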